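## Assumptions
- 2,4-Dihydroxy-5-methoxybenzaldehyde is purchased.
- The cinchona catalyst is used as the pseudo-enantiomer that delivers the (2S) sense.

**Target check.** Kushenol V is a (2S)-flavanone with a 5,7-dihydroxy-6-prenyl A ring and a 2',4'-dihydroxy-5'-methoxyphenyl B ring. In the target SMILES the C2 neighbours are ordered aryl, H, O1, C3 with "@@". The CIP priorities are O1 > aryl > C3 > H, and this gives (S).

## Retrosynthetic overview
1. Disconnect O1–C2 (intramolecular oxa-Michael) to give the 2',4',6'-trihydroxy-3'-prenylchalcone. C2, the only stereocenter, is set in this final ring-closing step, and the pyranone ring is the only ring formed in the route.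
2. Disconnect the chalcone C=C (Claisen–Schmidt) to give 3-prenylphloroacetophenone and 2,4-dihydroxy-5-methoxybenzaldehyde.
3. Disconnect the aryl–prenyl bond to give phloroacetophenone and prenyl bromide. Both aromatic rings are preformed, so no protecting groups are needed.

## Forward route

**Step 1**
Reactants: 1 (2,4,6-trihydroxyacetophenone); 2 (prenyl bromide)
Product: 3 (1-[2,4,6-trihydroxy-3-(3-methylbut-2-en-1-yl)phenyl]ethan-1-one)
Conditions: 2 (1.0 equiv), KOH (2.5 equiv), MeOH/H2O 1:1, 0 °C→rt, 3 h; cold 1 M HCl to pH 3
Reagents that add atoms: prenyl bromide, CC(C)=CCBr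
Why: Ambident C-alkylation of the phloroglucinol-type phenoxide. The two flanking sites are equivalent by symmetry, so only one mono-C-prenyl regioisomer forms. The yield is moderate, and O-prenyl and diprenyl by-products are removed by chromatography.

**Step 2**
Reactants: 3 (3-prenylphloroacetophenone); 4 (2,4-dihydroxy-5-methoxybenzaldehyde)
Product: 5 ((E)-3-(2,4-dihydroxy-5-methoxyphenyl)-1-[2,4,6-trihydroxy-3-(3-methylbut-2-en-1-yl)phenyl]prop-2-en-1-one)
Conditions: KOH (10 equiv), EtOH, N2, rt, 72 h; then 0 °C aq. citric acid to pH 4
Reagents that add atoms: none (the aldehyde is a reactant; water is lost)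
Why: Claisen–Schmidt condensation. Only the acetyl CH3 of 3 can enolize, and excess base carries the phenolate-deactivated aldehyde through. In base the chalcone stays as its phenolate and does not close. The cold, weakly acidic quench limits uncatalyzed racemic cyclization.

**Step 3**
Reactants: 5 ((E)-chalcone); 6 (catalyst, 10 mol %: N-(6'-methoxycinchonan-9-yl)-N'-[3,5-bis(trifluoromethyl)phenyl]squaramide, i.e. quinidine- or quinine-derived 9-amino-9-deoxy-epi squaramide, whichever leads to (2S)-7)
Product: 7 (Kushenol V, (2S)-2',4',5,7-tetrahydroxy-5'-methoxy-6-prenylflavanone)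
Conditions: 6 (10 mol %), toluene/THF 3:1, 4 Å MS, 5 °C, 72 h
Reagents that add atoms: none (the catalyst is not incorporated)
Why: Proposed new method: enantioselective intramolecular oxa-Michael (flavanone-forming) cyclization of a fully unprotected 2',6'-dihydroxychalcone that carries a 3'-prenyl group and a free ortho-phenol on the B ring. The closest known reaction is the cinchona-thiourea or squaramide oxa-Michael cyclization of 2'-hydroxychalcones. The prenyl group ortho to the 2'-OH favors the O–H of that phenol pointing at the carbonyl (intramolecular H-bond). This leaves the unhindered 6'-OH on the enone side, so only that phenol is deprotonated and delivered by the quinuclidine. The squaramide N–H groups bind the carbonyl and enone, and the resulting ion pair shields one enone face to set (2S). Closure through the 6'-OH gives the 6-prenyl flavanone rather than the 8-prenyl isomer. No later step touches C2.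

## Compound list
1 | 2,4,6-trihydroxyacetophenone | CC(=O)c1c(O)cc(O)cc1O | starting material
2 | prenyl bromide (1-bromo-3-methylbut-2-ene) | CC(C)=CCBr | starting material
3 | 1-[2,4,6-trihydroxy-3-(3-methylbut-2-en-1-yl)phenyl]ethan-1-one | CC(=O)c1c(O)cc(O)c(CC=C(C)C)c1O | intermediate
4 | 2,4-dihydroxy-5-methoxybenzaldehyde | COc1cc(C=O)c(O)cc1O | starting material
5 | (E)-2',4',6',2,4-pentahydroxy-5-methoxy-3'-prenylchalcone | COc1cc(/C=C/C(=O)c2c(O)cc(O)c(CC=C(C)C)c2O)c(O)cc1O | intermediate
6 | quinidine- or quinine-derived 9-amino-9-deoxy-epi squaramide bearing 3,5-(CF3)2C6H3 (organocatalyst, 10 mol %; the structure does not show its hand) | COC1=CC2=C(C=CN=C2C=C1)C(C3CC4CCN3CC4C=C)NC5=C(NC6=CC(=CC(=C6)C(F)(F)F)C(F)(F)F)C(=O)C5=O | starting material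
7 | Kushenol V | COc1cc([C@@H]2CC(=O)c3c(cc(O)c(CC=C(C)C)c3O)O2)c(O)cc1O | target

## Totals
Total steps: 3. Longest linear sequence: 3 (1 → 3 → 5 → 7).

## Three steps most likely to fail
1. **Step 3 (proposed new step).** Risks are acidic phenols quenching the amine catalyst, a racemic background cyclization, and poor 6-/8-prenyl discrimination.
   Fallback (known chemistry, different approach): cyclize 5 with NaOAc in refluxing EtOH to the racemic flavanones. Separate the 6- and 8-prenyl regioisomers by preparative HPLC, then resolve the (±)-6-prenyl flavanone by chiral-phase preparative HPLC to isolate the (2S) enantiomer.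
2. **Step 2.** Unprotected polyphenolic partners may give low conversion or premature cyclization.
   Fallback: a protecting-group route. Condense the MOM-protected acetophenone with the MOM-protected aldehyde (Ba(OH)2, EtOH), then remove the MOM groups under mild acid (e.g. PPTS, t-BuOH, 60 °C) to give 5.
3. **Step 1.** Yield and mono-/di-/O-prenyl selectivity may be poor.
   Fallback: tris-MOM-protect phloroacetophenone, do a directed ortho-lithiation at C3, and prenylate with prenyl bromide/CuBr·SMe2. Then remove the MOM groups to give 3.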